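## Retrosynthetic overview

1. The target is opened to an acyclic ynone–methyl ketone. One acid-relay operation closes the pyran ring first (6-endo oxa-Michael of the C1 hydroxyl), then the carbocycle (aldol condensation of the C6 methyl ketone onto C4a).
2. The ynone comes from a C4–C4a alkynyl–aldehyde coupling of a side-chain iodoenyne with a C1/C8a/C8/C7 aldehyde, followed by chelation-controlled acetyl-anion addition at C7 and propargylic oxidation.
3. The aldehyde comes from methylglyoxal and 3-silyloxypropanal by an amine-catalysed anti cross-aldol reaction (sets C8 and C8a).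
4. The iodoenyne comes from an α-hydroxy ketone and a silylbutadiyne (chelation-controlled alkynylation sets C3', hydroalumination sets the E-alkene). The α-hydroxy ketone comes from methylglyoxal and an (E)-crotylboronate by chiral phosphoric acid crotylboration (sets C4' and C5').
5. Locants: isochromene numbering for the bicycle (C1, O2, C3, C4, C4a, C5–C8, C8a), primes for the heptenyl chain. Target = (7S,8R,8aS), side chain (1'E,3'R,4'R,5'R).

Assumption: the sense of induction of (R)-TRIP and of the (S)-prolinol catalyst is taken from their standard models; if a substrate responds oppositely, the enantiomeric catalyst is used.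
Assumption: anhydrous methylglyoxal for step 1 is obtained by distilling the commercial aqueous solution; step 6 uses the aqueous solution directly.

## Route

Step 1
Reactants: 1 methylglyoxal (anhydrous monomer, freshly distilled); 2 (E)-crotylboronic acid pinacol ester
Product: 4 (3R,4R)-3-hydroxy-4-methylhex-5-en-2-one, via pinacol borate ester 3 (not isolated)
Conditions: (R)-TRIP [(R)-3,3'-bis(2,4,6-triisopropylphenyl)-1,1'-binaphthyl-2,2'-diyl hydrogen phosphate] (5 mol%), 4 Å MS, toluene, −40 °C; then aq. NaHCO3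
Reagents that add atoms: none
Why: Chiral phosphoric acid-catalysed crotylboration: the aldehyde reacts far faster than the ketone, the closed chair transition state turns the E-boronate into the anti adduct (C4'–OH/C5'–Me), and the phosphate-bound boronate fixes the aldehyde face, so both centres come from the catalyst.

Step 2
Reactants: 4 (3R,4R)-3-hydroxy-4-methylhex-5-en-2-one
Product: 5 (3R,4R)-3-hydroxy-4-methylhexan-2-one
Conditions: H2 (1 atm), 10% Pd/C, EtOAc, 20 °C
Reagents that add atoms: none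
Why: Heterogeneous hydrogenation of the monosubstituted alkene converts the vinyl group into the ethyl terminus without touching the ketone or either stereocentre.

Step 3
Reactants: 5 (3R,4R)-3-hydroxy-4-methylhexan-2-one; 6 1,4-bis(trimethylsilyl)buta-1,3-diyne
Product: 9 (5R,6R,7R)-5,7-dimethyl-1-(trimethylsilyl)nona-1,3-diyne-5,6-diol, via lithium 4-(trimethylsilyl)buta-1,3-diynide 7 (not isolated), via 4-(trimethylsilyl)buta-1,3-diynylmagnesium bromide 8 (not isolated)
Conditions: 6, MeLi·LiBr, THF, −78 to 20 °C; MgBr2·OEt2, −78 °C; then 5 (2.3 equiv of 8 per 5), −78 to −20 °C; then H2O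
Reagents that add atoms: none
Why: Cram-chelate addition of an alkynyl Grignard reagent: the first equivalent forms the magnesium alkoxide of 5, the five-membered O–Mg–O=C chelate exposes the carbonyl face on the side of the C4' hydrogen, and the diynyl group enters there to give the 3',4'-syn diol (C3' = R).

Step 4
Reactants: 9 (5R,6R,7R)-5,7-dimethyl-1-(trimethylsilyl)nona-1,3-diyne-5,6-diol
Product: 10 (3E,5R,6R,7R)-5,7-dimethyl-1-(trimethylsilyl)non-3-en-1-yne-5,6-diol
Conditions: NaAlH2(OCH2CH2OCH3)2 (Red-Al, 3.5 equiv), THF, 0 to 20 °C; then aq. NaOH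
Reagents that add atoms: none
Why: Hydroxyl-directed trans-hydroalumination of a propargylic alcohol: the tertiary alkoxide delivers hydride only to the adjacent alkyne and protonolysis of the vinylalane gives the E-alkene while the silylalkyne is kept.

Step 5
Reactants: 10 (3E,5R,6R,7R)-5,7-dimethyl-1-(trimethylsilyl)non-3-en-1-yne-5,6-diol
Product: 11 (3E,5R,6R,7R)-1-iodo-5,7-dimethylnon-3-en-1-yne-5,6-diol
Conditions: NIS (1.2 equiv), AgNO3 (10 mol%), acetone, 20 °C, dark
Reagents that add atoms: N-iodosuccinimide O=C1CCC(=O)N1I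
Why: Silver-catalysed iododesilylation of the alkynylsilane (through the silver acetylide) gives the 1-iodoalkyne needed for chromium-mediated coupling and leaves the conjugated alkene and the diol alone.

Step 6
Reactants: 1 methylglyoxal (40% aqueous solution); 12 3-[(tert-butyldimethylsilyl)oxy]propanal
Product: 13 (2S,3R)-2-{[(tert-butyldimethylsilyl)oxy]methyl}-3-hydroxy-4-oxopentanal
Conditions: (S)-α,α-bis[3,5-bis(trifluoromethyl)phenyl]prolinol (10 mol%), DMF, 4 °C, slow addition of 12; extractive work-up, short silica plug, used at once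
Reagents that add atoms: none
Why: Enamine-mediated direct cross-aldol reaction: 12 is the enamine donor, the glyoxal-type aldehyde of 1 is the most electrophilic carbonyl present, and the hydrogen-bond-directed (proline-type) transition state gives the anti aldol that fixes C8 (R) and C8a.

Step 7
Reactants: 11 (3E,5R,6R,7R)-1-iodo-5,7-dimethylnon-3-en-1-yne-5,6-diol; 13 (2S,3R)-2-{[(tert-butyldimethylsilyl)oxy]methyl}-3-hydroxy-4-oxopentanal
Product: 14 (3R,4R,5RS,8E,10R,11R,12R)-4-{[(tert-butyldimethylsilyl)oxy]methyl}-3,5,10,11-tetrahydroxy-10,12-dimethyltetradec-8-en-6-yn-2-one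
Conditions: CrCl2 (6 equiv), THF–DMF, 20 °C; aqueous work-up
Reagents that add atoms: none
Why: Takai/Nozaki–Hiyama–Kishi-type alkynylation: divalent chromium inserts into the C–I bond and the non-basic alkynylchromium species adds to the aldehyde only, so the methyl ketone, the free hydroxyls and the epimerisable C8a centre survive; the new C4a carbinol is a mixture that is oxidised in step 9.

Step 8
Reactants: 14 (3R,4R,5RS,8E,10R,11R,12R)-4-{[(tert-butyldimethylsilyl)oxy]methyl}-3,5,10,11-tetrahydroxy-10,12-dimethyltetradec-8-en-6-yn-2-one; 15 ethyl vinyl ether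
Product: 19 (3S,4R,5R,6RS,9E,11R,12R,13R)-5-{[(tert-butyldimethylsilyl)oxy]methyl}-3,4,6,11,12-pentahydroxy-3,11,13-trimethylpentadec-9-en-7-yn-2-one, via 1-ethoxyvinyllithium 16 (not isolated), via 1-ethoxyvinylmagnesium bromide 17 (not isolated), via enol ether adduct 18 (not isolated)
Conditions: 15, t-BuLi, THF, −78 to 0 °C; MgBr2·OEt2, −78 °C; then 14 (8 equiv of 17 per 14), −78 to −30 °C; then 0.5 M HCl, THF, 0 °C
Reagents that add atoms: water O
Why: Chelation-controlled (Cram cyclic) addition of an acetyl-anion equivalent: four equivalents are spent on the hydroxyls, the C8 magnesium alkoxide chelates the C7 ketone so the nucleophile enters on the side of the C8 hydrogen and gives the 7,8-syn diol (C7 = S), and dilute acid hydrolyses the enol ether to the methyl ketone.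

Step 9
Reactants: 19 (3S,4R,5R,6RS,9E,11R,12R,13R)-5-{[(tert-butyldimethylsilyl)oxy]methyl}-3,4,6,11,12-pentahydroxy-3,11,13-trimethylpentadec-9-en-7-yn-2-one
Product: 20 (3S,4R,5S,9E,11R,12R,13R)-5-{[(tert-butyldimethylsilyl)oxy]methyl}-3,4,11,12-tetrahydroxy-3,11,13-trimethylpentadec-9-en-7-yne-2,6-dione
Conditions: MnO2 (activated, 20 equiv), CH2Cl2, 20 °C
Reagents that add atoms: none
Why: Chemoselective MnO2 oxidation of the propargylic alcohol to the conjugated ynone; the unactivated secondary and the tertiary alcohols are not oxidised and the neutral conditions spare C8a.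

Step 10
Reactants: 20 (3S,4R,5S,9E,11R,12R,13R)-5-{[(tert-butyldimethylsilyl)oxy]methyl}-3,4,11,12-tetrahydroxy-3,11,13-trimethylpentadec-9-en-7-yne-2,6-dione
Product: 23 (7S,8R,8aS)-3-[(1E,3R,4R,5R)-3,4-dihydroxy-3,5-dimethylhept-1-en-1-yl]-7,8-dihydroxy-7-methyl-1,7,8,8a-tetrahydro-6H-isochromen-6-one, via hydroxy ynone 21 (not isolated), via dihydropyranone 22 (not isolated)
Conditions: TsOH·H2O (0.2 equiv), MeOH–CH2Cl2 (1:4), 0 to 30 °C; then NaHCO3
Reagents that add atoms: none
Why: Proposed new method: one Brønsted acid relays three events, namely methanolysis of the primary silyl ether, 6-endo-dig oxa-Michael addition of the freed C1 hydroxyl to the ynone (giving 22), and a 6-(enolendo)-exo-trig aldol condensation in which the enol (or methyl enol ether) of the C6 methyl ketone, the only enolisable site next to quaternary C7, attacks the O-protonated vinylogous ester (a 4-hydroxy-2,3-dihydropyrylium ion) at C4a, after which the carbinol loses water through the oxygen-stabilised cation to give the push–pull dienone; a pyranone closed wrongly through the hindered C8 hydroxyl can only revert by acid-catalysed vinylogous transesterification because its aldol product would be a bridgehead alkene, and no stereocentre is made or broken; the closest known chemistry is the acid-mediated desilylative cyclisation of β-silyloxy ynones to dihydropyranones, Robinson-type aldol cyclodehydration and Knoevenagel condensation at C4 of 4-pyranones.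

## Compound list

1 | methylglyoxal (2-oxopropanal) | CC(=O)C=O | starting material
2 | (E)-crotylboronic acid pinacol ester, 2-[(2E)-but-2-en-1-yl]-4,4,5,5-tetramethyl-1,3,2-dioxaborolane | C/C=C/CB1OC(C)(C)C(C)(C)O1 | starting material
3 | 2-{[(3R,4R)-4-methyl-2-oxohex-5-en-3-yl]oxy}-4,4,5,5-tetramethyl-1,3,2-dioxaborolane | C=C[C@@H](C)[C@@H](OB1OC(C)(C)C(C)(C)O1)C(C)=O | intermediate
4 | (3R,4R)-3-hydroxy-4-methylhex-5-en-2-one | C=C[C@@H](C)[C@@H](O)C(C)=O | intermediate
5 | (3R,4R)-3-hydroxy-4-methylhexan-2-one | CC[C@@H](C)[C@@H](O)C(C)=O | intermediate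
6 | 1,4-bis(trimethylsilyl)buta-1,3-diyne | C[Si](C)(C)C#CC#C[Si](C)(C)C | starting material
7 | lithium 4-(trimethylsilyl)buta-1,3-diynide | [Li]C#CC#C[Si](C)(C)C | intermediate
8 | 4-(trimethylsilyl)buta-1,3-diynylmagnesium bromide | Br[Mg]C#CC#C[Si](C)(C)C | intermediate
9 | (5R,6R,7R)-5,7-dimethyl-1-(trimethylsilyl)nona-1,3-diyne-5,6-diol | CC[C@@H](C)[C@@H](O)[C@](C)(O)C#CC#C[Si](C)(C)C | intermediate
10 | (3E,5R,6R,7R)-5,7-dimethyl-1-(trimethylsilyl)non-3-en-1-yne-5,6-diol | CC[C@@H](C)[C@@H](O)[C@](C)(O)/C=C/C#C[Si](C)(C)C | intermediate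
11 | (3E,5R,6R,7R)-1-iodo-5,7-dimethylnon-3-en-1-yne-5,6-diol | CC[C@@H](C)[C@@H](O)[C@](C)(O)/C=C/C#CI | intermediate
12 | 3-[(tert-butyldimethylsilyl)oxy]propanal | O=CCCO[Si](C)(C)C(C)(C)C | starting material
13 | (2S,3R)-2-{[(tert-butyldimethylsilyl)oxy]methyl}-3-hydroxy-4-oxopentanal | CC(=O)[C@H](O)[C@@H](C=O)CO[Si](C)(C)C(C)(C)C | intermediate
14 | (3R,4R,5RS,8E,10R,11R,12R)-4-{[(tert-butyldimethylsilyl)oxy]methyl}-3,5,10,11-tetrahydroxy-10,12-dimethyltetradec-8-en-6-yn-2-one | CC[C@@H](C)[C@@H](O)[C@](C)(O)/C=C/C#CC(O)[C@@H](CO[Si](C)(C)C(C)(C)C)[C@@H](O)C(C)=O | intermediate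
15 | ethyl vinyl ether | C=COCC | starting material
16 | 1-ethoxyvinyllithium | [Li]C(=C)OCC | intermediate
17 | 1-ethoxyvinylmagnesium bromide | Br[Mg]C(=C)OCC | intermediate
18 | (3S,4R,5R,6RS,9E,11R,12R,13R)-5-{[(tert-butyldimethylsilyl)oxy]methyl}-2-ethoxy-3,11,13-trimethylpentadeca-1,9-dien-7-yne-3,4,6,11,12-pentol | CC[C@@H](C)[C@@H](O)[C@](C)(O)/C=C/C#CC(O)[C@@H](CO[Si](C)(C)C(C)(C)C)[C@@H](O)[C@](C)(O)C(=C)OCC | intermediate
19 | (3S,4R,5R,6RS,9E,11R,12R,13R)-5-{[(tert-butyldimethylsilyl)oxy]methyl}-3,4,6,11,12-pentahydroxy-3,11,13-trimethylpentadec-9-en-7-yn-2-one | CC[C@@H](C)[C@@H](O)[C@](C)(O)/C=C/C#CC(O)[C@@H](CO[Si](C)(C)C(C)(C)C)[C@@H](O)[C@](C)(O)C(C)=O | intermediate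
20 | (3S,4R,5S,9E,11R,12R,13R)-5-{[(tert-butyldimethylsilyl)oxy]methyl}-3,4,11,12-tetrahydroxy-3,11,13-trimethylpentadec-9-en-7-yne-2,6-dione | CC[C@@H](C)[C@@H](O)[C@](C)(O)/C=C/C#CC(=O)[C@@H](CO[Si](C)(C)C(C)(C)C)[C@@H](O)[C@](C)(O)C(C)=O | intermediate
21 | (3S,4R,5S,9E,11R,12R,13R)-3,4,11,12-tetrahydroxy-5-(hydroxymethyl)-3,11,13-trimethylpentadec-9-en-7-yne-2,6-dione | CC[C@@H](C)[C@@H](O)[C@](C)(O)/C=C/C#CC(=O)[C@@H](CO)[C@@H](O)[C@](C)(O)C(C)=O | intermediate
22 | (3S)-3-[(1R,2S)-1,2-dihydroxy-2-methyl-3-oxobutyl]-6-[(1E,3R,4R,5R)-3,4-dihydroxy-3,5-dimethylhept-1-en-1-yl]-2,3-dihydro-4H-pyran-4-one | CC[C@@H](C)[C@@H](O)[C@](C)(O)/C=C/C1=CC(=O)[C@@H](CO1)[C@@H](O)[C@](C)(O)C(C)=O | intermediate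
23 | (7S,8R,8aS)-3-[(1E,3R,4R,5R)-3,4-dihydroxy-3,5-dimethylhept-1-en-1-yl]-7,8-dihydroxy-7-methyl-1,7,8,8a-tetrahydro-6H-isochromen-6-one | CC[C@@H](C)[C@@H](O)[C@](C)(O)/C=C/C1=CC2=CC(=O)[C@@](C)(O)[C@H](O)[C@@H]2CO1 | target

## Step count and risks

Total steps: 10. Longest linear sequence: 9 steps (steps 1–5, then 7–10).

The three steps most likely to fail are steps 10, 6 and 8.

For step 10, the unprecedented acid relay may stall at the dihydropyranone, erode C8a by enolisation, or damage the tertiary allylic diol. The fallback sets out from 20 and comes back at 23 using known reactions only. Compound 20 is desilylated and cyclised in the established two-stage way (PPTS, MeOH; then AgOSO2CF3 5 mol%, CH2Cl2) and 22 is isolated. All four hydroxyls are capped (Et3SiOSO2CF3, 2,6-lutidine, CH2Cl2, −78 °C) to give the tetrakis(triethylsilyl) ether F1. LiN(SiMe3)2 in THF at −78 °C forms the kinetic methyl-ketone enolate, which adds 1,2 to the vinylogous ester carbonyl as in a Stork–Danheiser addition to give the bicyclic carbinol F2. PPTS in CH2Cl2 removes water to give the protected dienone F3, and HF·pyridine in THF then releases 23.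

For step 6, methylglyoxal may degrade the amine catalyst or react without facial control, and the β-silyloxy donor may eliminate. The fallback sets out from 12 and comes back at 14. It uses the documented proline cross-aldol with an α-thioacetal aldehyde acceptor. 2-Methyl-1,3-dithiane-2-carbaldehyde F4 is made from 2-methyl-1,3-dithiane (n-BuLi, then DMF). L-Proline (10 mol%, DMF, 4 °C) couples it with 12 to the anti aldol F5. The CrCl2 coupling with 11 gives the dithiane-masked tetraol F6. MeI and CaCO3 in aqueous MeCN then unveil the methyl ketone, giving 14.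

For step 8, the tetra-alkoxide of 14 may be too insoluble or too crowded for clean chelation-controlled addition. The fallback sets out from 13 and comes back at 19 by installing the acetyl unit before the fragments are joined. Compound 13 is converted to its dimethyl acetal F7 (HC(OMe)3, TsOH cat., MeOH, 0 °C). Reagent 17 (2.5 equiv) adds to this mono-hydroxy ketone under the same chelate control to give the enol ether F8. Wet Amberlyst-15 in acetone hydrolyses both the enol ether and the acetal to the keto aldehyde F9, which may rest largely as its five-membered lactol. The ketone-tolerant CrCl2 coupling of F9 with 11 gives 19.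

Further compounds

F1 | step 10 | (3S)-3-[(1R,2S)-2-methyl-3-oxo-1,2-bis(triethylsilyloxy)butyl]-6-[(1E,3R,4R,5R)-3,5-dimethyl-3,4-bis(triethylsilyloxy)hept-1-en-1-yl]-2,3-dihydro-4H-pyran-4-one | CC[C@@H](C)[C@@H](O[Si](CC)(CC)CC)[C@](C)(O[Si](CC)(CC)CC)/C=C/C1=CC(=O)[C@@H](CO1)[C@@H](O[Si](CC)(CC)CC)[C@](C)(O[Si](CC)(CC)CC)C(C)=O
F2 | step 10 | (4aRS,7S,8R,8aS)-4a-hydroxy-7-methyl-7,8-bis(triethylsilyloxy)-3-[(1E,3R,4R,5R)-3,5-dimethyl-3,4-bis(triethylsilyloxy)hept-1-en-1-yl]-4a,5,8,8a-tetrahydro-1H-isochromen-6(7H)-one | CC[C@@H](C)[C@@H](O[Si](CC)(CC)CC)[C@](C)(O[Si](CC)(CC)CC)/C=C/C1=CC2(O)CC(=O)[C@@](C)(O[Si](CC)(CC)CC)[C@H](O[Si](CC)(CC)CC)[C@@H]2CO1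
F3 | step 10 | (7S,8R,8aS)-7-methyl-7,8-bis(triethylsilyloxy)-3-[(1E,3R,4R,5R)-3,5-dimethyl-3,4-bis(triethylsilyloxy)hept-1-en-1-yl]-1,7,8,8a-tetrahydro-6H-isochromen-6-one | CC[C@@H](C)[C@@H](O[Si](CC)(CC)CC)[C@](C)(O[Si](CC)(CC)CC)/C=C/C1=CC2=CC(=O)[C@@](C)(O[Si](CC)(CC)CC)[C@H](O[Si](CC)(CC)CC)[C@@H]2CO1
F4 | step 6 | 2-methyl-1,3-dithiane-2-carbaldehyde | CC1(C=O)SCCCS1
F5 | step 6 | (2S,3R)-2-{[(tert-butyldimethylsilyl)oxy]methyl}-3-hydroxy-3-(2-methyl-1,3-dithian-2-yl)propanal | CC1(SCCCS1)[C@H](O)[C@@H](C=O)CO[Si](C)(C)C(C)(C)C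
F6 | step 6 | (1R,2R,3RS,6E,8R,9R,10R)-2-{[(tert-butyldimethylsilyl)oxy]methyl}-8,10-dimethyl-1-(2-methyl-1,3-dithian-2-yl)dodec-6-en-4-yne-1,3,8,9-tetrol | CC[C@@H](C)[C@@H](O)[C@](C)(O)/C=C/C#CC(O)[C@@H](CO[Si](C)(C)C(C)(C)C)[C@@H](O)C1(C)SCCCS1
F7 | step 8 | (3R,4S)-4-{[(tert-butyldimethylsilyl)oxy]methyl}-3-hydroxy-5,5-dimethoxypentan-2-one | CC(=O)[C@H](O)[C@@H](C(OC)OC)CO[Si](C)(C)C(C)(C)C
F8 | step 8 | (3S,4R,5S)-5-{[(tert-butyldimethylsilyl)oxy]methyl}-2-ethoxy-6,6-dimethoxy-3-methylhex-1-ene-3,4-diol | CCOC(=C)[C@@](C)(O)[C@H](O)[C@@H](C(OC)OC)CO[Si](C)(C)C(C)(C)C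
F9 | step 8 | (2S,3R,4S)-2-{[(tert-butyldimethylsilyl)oxy]methyl}-3,4-dihydroxy-4-methyl-5-oxohexanal | CC(=O)[C@@](C)(O)[C@H](O)[C@@H](C=O)CO[Si](C)(C)C(C)(C)C
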